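**Retrosynthetic overview**
1. 16 ⇒ alkene 15 (C1=C10 epoxidised last, reagent-controlled) ⇒ alcohol 13 + senecioyl chloride 14 ⇒ 8-ketone 12 (CBS reduction).
2. Butenolide of 12 ⇒ ten-membered epoxy 1,3-dione 6 + acetoxypyruvate 9: Knoevenagel at C7, then epoxide-directed reduction of C6 and lactonisation onto O6.
3. Ten-membered ring of 6 ⇒ cis-fused bicyclic ketol 5: the six-membered ring of 2 is enlarged by four carbons by cutting the shared C1–C6 bond through the alkoxy radical (key step).
4. 5 ⇒ epoxy ketone 2 + pent-3-yn-2-one 3 (Michael addition, aldol addition); 2 ⇒ 3-methylcyclohexenone 1 (asymmetric epoxidation, the only source of absolute configuration).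
5. Ring order: oxirane C4/C5 → second six-membered ring (temporary) → ten-membered ring → butenolide → oxirane C1/C10.

Target as read: 13-acetoxy-1,10:4,5-diepoxy-8-(3-methylbut-2-enoyloxy)germacr-7(11)-en-12,6-olide, (1S,4S,5R,6R,8R,10R); in both oxiranes the two ring carbons are cis.
Numbering: germacrane numbering throughout (C1–C10 ring, C11 lactone α-carbon, C12 lactone carbonyl, C13 CH2OAc carbon, C14 methyl on C10, C15 methyl on C4), also for the atoms of earlier intermediates that become these positions.
Assumption: the facial sense of the chiral catalysts in steps 1, 7 and 9 follows their usual models; where it proves opposite, the enantiomeric catalyst is used.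

**Step 1**
Reactants: 1 3-methylcyclohex-2-en-1-one
Product: 2 (2S,3S)-2,3-epoxy-3-methylcyclohexan-1-one
Conditions: 9-amino-9-deoxy-epi-quinine bis(trifluoroacetate) (10 mol%), 50% aq. H2O2 (1.5 equiv), 1,4-dioxane, 50 °C
Reagents that add atoms: hydrogen peroxide, OO
Why: Amine-catalysed asymmetric Weitz–Scheffer epoxidation of a cyclic enone; the chiral primary ammonium salt forms the iminium ion and directs hydroperoxide to one face of C3, and ring closure gives the cis-oxirane, setting the two centres that become C5 and C4.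

**Step 2**
Reactants: 2 (2S,3S)-2,3-epoxy-3-methylcyclohexan-1-one; 3 pent-3-yn-2-one
Product: 5 (4aR,7S,8R,8aR)-7,8-epoxy-8a-hydroxy-4,7-dimethyl-4a,5,6,7,8,8a-hexahydronaphthalen-2(1H)-one, via Michael adduct 4 (not isolated)
Conditions: KN(SiMe3)2 (1.05 equiv), THF, −78 °C; 3 (1.1 equiv), −78 → −40 °C; AcOH (1.05 equiv); then K2CO3 (0.3 equiv), MeOH, 0 °C
Reagents that add atoms: none
Why: Michael addition of the α'-enolate (the only enolisable side of 2) to the methyl-bearing alkyne carbon, then base-catalysed intramolecular aldol addition (first half of a Robinson annulation, stopped at the ketol by the mild conditions); the E/Z isomers of 4 equilibrate through the dienolate and only the Z isomer can close, the methyl-ketone carbon adds to the epoxy ketone anti to the oxirane C–O bond, and the cis ring fusion is the equilibrium one (both new centres are erased in step 3).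

**Step 3**
Reactants: 5 (4aR,7S,8R,8aR)-7,8-epoxy-8a-hydroxy-4,7-dimethyl-4a,5,6,7,8,8a-hexahydronaphthalen-2(1H)-one
Product: 6 (1S,6Z,10S)-6,10-dimethyl-11-oxabicyclo[8.1.0]undec-6-ene-2,4-dione
Conditions: [Ir(dF(CF3)ppy)2(5,5'-d(CF3)bpy)]PF6 (2 mol%), 2,4,6-collidine (0.5 equiv), blue LEDs (450 nm), CH2Cl2, 23 °C
Reagents that add atoms: none
Why: Proposed new method: catalytic redox-neutral alkoxy-radical ring expansion of a ring-fusion ketol; proton-coupled electron transfer from the tertiary O–H to the excited iridium complex and collidine gives the C6 alkoxy radical, β-scission cuts the shared C1–C6 bond (the only one of the three candidates that leaves a secondary allylic radical vinylogous to the C8 carbonyl; the others would give an oxiranyl or a primary radical), the reduced iridium complex returns the electron to give the dienolate, and collidinium protonates it at C9 so the new C1=C10 bond stays out of conjugation; the scission is irreversible, which matters because the purely anionic retro-aldol route is not expected to be downhill (the enolate of 4 is the anionic sink); in the cis-fused ketol the ring A bond C1–C2 is pseudo-axial on the enone ring B when C1–C6 overlaps with the enone π system, so C2 ends cis to C9 (Z); closest known reaction types are hypoiodite alkoxy-radical fragmentation of bicyclic tertiary alcohols to medium rings and photocatalytic PCET ring opening and ring expansion of cycloalkanols.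

**Step 4**
Reactants: 7 methyl 3-bromo-2-oxopropanoate; 8 potassium acetate
Product: 9 methyl 3-acetoxy-2-oxopropanoate
Conditions: acetone, 0 → 23 °C
Reagents that add atoms: none
Why: SN2 displacement of the activated α-keto bromide by acetate.

**Step 5**
Reactants: 6 (1S,6Z,10S)-6,10-dimethyl-11-oxabicyclo[8.1.0]undec-6-ene-2,4-dione; 9 methyl 3-acetoxy-2-oxopropanoate
Product: 10 methyl 3-acetoxy-2-[(1S,6Z,10S)-6,10-dimethyl-2,4-dioxo-11-oxabicyclo[8.1.0]undec-6-en-3-ylidene]propanoate
Conditions: ethylenediammonium diacetate (10 mol%), 4 Å molecular sieves, CH2Cl2, 0 → 23 °C (6 used freshly)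
Reagents that add atoms: none
Why: Knoevenagel condensation of the only doubly activated methylene (C7) with the activated ketone of the α-keto ester forms the C7=C11 bond with C12 and C13 in place; either alkene geometry is acceptable because it equilibrates in step 6.

**Step 6**
Reactants: 10 methyl 3-acetoxy-2-[(1S,6Z,10S)-6,10-dimethyl-2,4-dioxo-11-oxabicyclo[8.1.0]undec-6-en-3-ylidene]propanoate
Product: 12 (1(10)Z,4S,5R,6R)-13-acetoxy-4,5-epoxy-8-oxogermacra-1(10),7(11)-dien-12,6-olide, via hydroxy ester 11 (not isolated)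
Conditions: Zn(BH4)2 (0.6 equiv), Et2O, −40 °C; aq. NH4Cl; then PBu3 (5 mol%), CH2Cl2, 23 °C
Reagents that add atoms: none
Why: Chelation-controlled zinc borohydride reduction of an α,β-epoxy ketone; zinc bridges the oxirane and C6 carbonyl oxygens, which activates C6 over the unchelated C8 ketone and sends hydride anti to C4 (erythro epoxy alcohol, 6R), and phosphine-catalysed E/Z equilibration of the remaining ene-dione followed by lactonisation of the cis γ-hydroxy ester gives the butenolide on O6 only, since C8 is still a ketone.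

**Step 7**
Reactants: 12 (1(10)Z,4S,5R,6R)-13-acetoxy-4,5-epoxy-8-oxogermacra-1(10),7(11)-dien-12,6-olide
Product: 13 (1(10)Z,4S,5R,6R,8R)-13-acetoxy-4,5-epoxy-8-hydroxygermacra-1(10),7(11)-dien-12,6-olide
Conditions: (S)-1-methyl-3,3-diphenyltetrahydro-1H,3H-pyrrolo[1,2-c][1,3,2]oxazaborole (20 mol%), catecholborane (1.5 equiv), toluene, −78 °C
Reagents that add atoms: none
Why: Corey–Bakshi–Shibata reduction; reagent-controlled 1,2-hydride delivery to the C8 ketone with the fully substituted alkenyl carbon C7 as the large group and C9H2 as the small one gives 8R, and the neutral conditions spare the acidic C6–H, the oxirane and the esters.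

**Step 8**
Reactants: 13 (1(10)Z,4S,5R,6R,8R)-13-acetoxy-4,5-epoxy-8-hydroxygermacra-1(10),7(11)-dien-12,6-olide; 14 3-methylbut-2-enoyl chloride
Product: 15 (1(10)Z,4S,5R,6R,8R)-13-acetoxy-4,5-epoxy-8-(3-methylbut-2-enoyloxy)germacra-1(10),7(11)-dien-12,6-olide
Conditions: pyridine (3 equiv), 4-(dimethylamino)pyridine (5 mol%), CH2Cl2, 0 °C
Reagents that add atoms: none
Why: Nucleophile-catalysed acylation of the secondary allylic alcohol by the acid chloride under weakly basic conditions that touch no stereocentre.

**Step 9**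
Reactants: 15 (1(10)Z,4S,5R,6R,8R)-13-acetoxy-4,5-epoxy-8-(3-methylbut-2-enoyloxy)germacra-1(10),7(11)-dien-12,6-olide
Product: 16 (1S,4S,5R,6R,8R,10R)-13-acetoxy-1,10:4,5-diepoxy-8-(3-methylbut-2-enoyloxy)germacr-7(11)-en-12,6-olide
Conditions: 1,2:4,5-di-O-isopropylidene-β-L-erythro-2,3-hexodiulo-2,6-pyranose (30 mol%), KHSO5 (1.5 equiv, as 2KHSO5·KHSO4·K2SO4), K2CO3 buffer (pH 10.5), Bu4NHSO4 (5 mol%), MeCN/CH2(OMe)2/H2O, 0 °C
Reagents that add atoms: potassium peroxymonosulfate, [K+].[O-]S(=O)(=O)OO
Why: Shi asymmetric epoxidation; the chiral dioxirane attacks the only electron-rich alkene (butenolide and senecioate C=C are electron-poor) through a spiro transition state, and the L-configured ketone is chosen because the model gives the (1S,10R) oxirane with it on this trisubstituted Z-alkene, setting C1 and C10 by reagent control.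

**Compound list**
1 | 3-methylcyclohex-2-en-1-one | CC1=CC(=O)CCC1 | starting material
2 | (2S,3S)-2,3-epoxy-3-methylcyclohexan-1-one | O=C1[C@H]2O[C@@]2(C)CCC1 | intermediate
3 | pent-3-yn-2-one | CC#CC(C)=O | starting material
4 | (2S,3S)-2,3-epoxy-3-methyl-6-(4-oxopent-2-en-2-yl)cyclohexan-1-one (C6 epimers, E/Z mixture) | O=C1[C@H]2O[C@@]2(C)CCC1C(C)=CC(C)=O | intermediate
5 | (4aR,7S,8R,8aR)-7,8-epoxy-8a-hydroxy-4,7-dimethyl-4a,5,6,7,8,8a-hexahydronaphthalen-2(1H)-one (cis-fused ketol) | O=C1C=C(C)[C@H]2CC[C@]3(C)O[C@@H]3[C@@]2(O)C1 | intermediate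
6 | (1S,6Z,10S)-6,10-dimethyl-11-oxabicyclo[8.1.0]undec-6-ene-2,4-dione (4,5-epoxy-6,8-dione in germacrane numbering) | O=C1[C@H]2O[C@@]2(C)CC/C=C(C)\CC(=O)C1 | intermediate
7 | methyl 3-bromo-2-oxopropanoate | COC(=O)C(=O)CBr | starting material
8 | potassium acetate | CC(=O)[O-].[K+] | starting material
9 | methyl 3-acetoxy-2-oxopropanoate | COC(=O)C(=O)COC(C)=O | intermediate
10 | methyl 3-acetoxy-2-[(1S,6Z,10S)-6,10-dimethyl-2,4-dioxo-11-oxabicyclo[8.1.0]undec-6-en-3-ylidene]propanoate (ylidene E/Z mixture) | CC(=O)OCC(C(=O)OC)=C2C(=O)[C@H]1O[C@@]1(C)CC/C=C(C)\CC2=O | intermediate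
11 | methyl (2E)-3-acetoxy-2-[(1R,2R,6Z,10S)-2-hydroxy-6,10-dimethyl-4-oxo-11-oxabicyclo[8.1.0]undec-6-en-3-ylidene]propanoate | CC(=O)OC/C(C(=O)OC)=C2/[C@@H](O)[C@H]1O[C@@]1(C)CC/C=C(C)\CC2=O | intermediate
12 | (1(10)Z,4S,5R,6R)-13-acetoxy-4,5-epoxy-8-oxogermacra-1(10),7(11)-dien-12,6-olide | CC(=O)OCC1=C2[C@@H](OC1=O)[C@H]1O[C@@]1(C)CC/C=C(C)\CC2=O | intermediate
13 | (1(10)Z,4S,5R,6R,8R)-13-acetoxy-4,5-epoxy-8-hydroxygermacra-1(10),7(11)-dien-12,6-olide | CC(=O)OCC1=C2[C@@H](OC1=O)[C@H]1O[C@@]1(C)CC/C=C(C)\C[C@H]2O | intermediate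
14 | 3-methylbut-2-enoyl chloride | CC(C)=CC(Cl)=O | starting material
15 | (1(10)Z,4S,5R,6R,8R)-13-acetoxy-4,5-epoxy-8-(3-methylbut-2-enoyloxy)germacra-1(10),7(11)-dien-12,6-olide | CC(=O)OCC1=C2[C@@H](OC1=O)[C@H]1O[C@@]1(C)CC/C=C(C)\C[C@H]2OC(=O)C=C(C)C | intermediate
16 | (1S,4S,5R,6R,8R,10R)-13-acetoxy-1,10:4,5-diepoxy-8-(3-methylbut-2-enoyloxy)germacr-7(11)-en-12,6-olide | CC(=O)OCC1=C2[C@@H](OC1=O)[C@H]1O[C@@]1(C)CC[C@@H]1O[C@]1(C)C[C@H]2OC(=O)C=C(C)C | target

**Step count and risks**
Total step count: 9. Longest linear sequence: 8 (steps 1, 2, 3, 5, 6, 7, 8, 9; step 4 is a one-step side branch).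

Three steps most likely to fail:

Step 3 (the proposed ring expansion). The photocatalytic O–H activation of a hindered tertiary ketol may be slow, or the delocalised radical may be protonated at C1 instead of C9. The fallback sets out from 5 and returns to 6 with known stoichiometric chemistry. PhI(OAc)2 and I2 under visible light in CH2Cl2 generate the same alkoxy radical through the hypoiodite; β-scission of the C1–C6 bond and iodine transfer give (1S,6Z,10S)-5-iodo-6,10-dimethyl-11-oxabicyclo[8.1.0]undec-6-ene-2,4-dione F1 (iodine on C9, epimers). Zn dust in AcOH/THF at 0 °C then removes the iodine through the zinc enolate, protonated at C9, to give 6.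

Step 6 (which ketone is reduced first decides which oxygen lactonises). If the C8 ketone competes, or hydride adds in a conjugate sense, the fallback masks C8 instead of relying on relative rates. It sets out from 10 and returns to 12. TBSOTf and Et3N in CH2Cl2 at −78 °C convert the C8 ketone, the only one with an enolisable α-CH2, into the C8 tert-butyldimethylsilyl dienol ether of 10 F2. Zn(BH4)2 then reduces the single remaining ketone at C6, and the hydroxy ester lactonises to the 8-silyloxy-1(10),7(11),8-triene lactone F3. Bu4NF buffered with AcOH at −40 °C releases the C8 ketone with protonation at C9 and gives 12.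

Step 9 (facial selectivity of the last epoxidation). The ring conformation may oppose the catalyst. The fallback replaces reagent-controlled oxygen transfer by substrate-controlled anti addition and closure, which puts the oxygen on the face opposite to the one a direct electrophilic oxidant attacks. It sets out from 15 and returns to 16. NBS in THF/H2O at 0 °C gives the (1R,10R)-1-bromo-10-hydroxy bromohydrin of 15 F4 (bromonium on the exposed face, water at the tertiary C10), and Ag2O in CH2Cl2 closes the oxirane with inversion at C1 to give 16.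

**Further compounds**
F1 | step 3 | (1S,6Z,10S)-5-iodo-6,10-dimethyl-11-oxabicyclo[8.1.0]undec-6-ene-2,4-dione (C5 epimers) | O=C1[C@H]2O[C@@]2(C)CC/C=C(C)\C(I)C(=O)C1
F2 | step 6 | C8 tert-butyldimethylsilyl dienol ether of 10 | CC(=O)OCC(C(=O)OC)=C2C(=O)[C@H]1O[C@@]1(C)CC/C=C(C)\C=C2O[Si](C)(C)C(C)(C)C
F3 | step 6 | (1(10)Z,4S,5R,6R)-13-acetoxy-8-(tert-butyldimethylsilyloxy)-4,5-epoxygermacra-1(10),7(11),8-trien-12,6-olide | CC(=O)OCC1=C2[C@@H](OC1=O)[C@H]1O[C@@]1(C)CC/C=C(C)\C=C2O[Si](C)(C)C(C)(C)C
F4 | step 9 | (1R,4S,5R,6R,8R,10R)-13-acetoxy-1-bromo-4,5-epoxy-10-hydroxy-8-(3-methylbut-2-enoyloxy)germacr-7(11)-en-12,6-olide | CC(=O)OCC1=C2[C@@H](OC1=O)[C@H]1O[C@@]1(C)CC[C@@H](Br)[C@@](O)(C)C[C@H]2OC(=O)C=C(C)C
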